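## Retrosynthetic overview

1. Target 28 ⇐ octa-O-allyl diketone 27 (deallylation) ⇐ carbinol 26 (oxidation) ⇐ seco keto aldehyde 25. The 12-membered ring is closed last, by CrCl2/NiCl2-mediated addition of the aryl iodide on ring B's resorcinol to the aldehyde at C-4 of ring A.
2. 25 ⇐ alcohol 16 (fragment A, as its aryl Grignard reagent) + Weinreb amide 22 (fragment B); this union makes the first aryl ketone.
3. Each cyclohexene ⇐ auxiliary-controlled endo Diels–Alder reaction of cinnamoyl imide 7 with an aryl diene (11 or 14), which sets C-3, C-4 and C-5. In fragment B, C-4 is then inverted by lactonization onto the ortho phenol and equilibration to the trans-fused lactone 20.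
4. 7, 11 and 14 ⇐ 2,4-dihydroxybenzaldehyde by iodination, O-allylation and Horner–Wadsworth–Emmons olefinations.
5. Ring order: cyclohexene A and cyclohexene B in parallel, then the macrocycle.

Assumption: the SMILES is taken literally, so the two cyclohexene units are C-4 epimers, (3R,4S,5R) in ring A (3,4-cis, 4,5-trans) and (3R,4R,5R) in ring B (3,4-trans, 4,5-cis); local numbering: C-1 carries the methyl group, C-3 the tetrasubstituted resorcinol ring, C-4 the carbonyl, C-5 the 2,4-dihydroxyphenyl group.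

## Route

Step 1
Reactants: 1 2,4-dihydroxybenzaldehyde
Product: 2 2,4-bis(allyloxy)benzaldehyde
Conditions: allyl bromide (2.5 equiv), K2CO3, DMF, 60 °C
Reagents that add atoms: allyl bromide, C=CCBr
Why: Williamson etherification (SN2) of both phenoxides; no stereocentre is involved.

Step 2
Reactants: 3 (R)-4-benzyloxazolidin-2-one; 4 bromoacetyl bromide
Product: 5 (R)-4-benzyl-3-(bromoacetyl)oxazolidin-2-one
Conditions: n-BuLi, THF, −78 °C; then 4, −78 → 0 °C
Reagents that add atoms: none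
Why: N-acylation of the lithiated oxazolidinone by the acid bromide, which leaves the auxiliary stereocentre untouched.

Step 3
Reactants: 5 (R)-4-benzyl-3-(bromoacetyl)oxazolidin-2-one
Product: 6 diethyl {2-[(R)-4-benzyl-2-oxooxazolidin-3-yl]-2-oxoethyl}phosphonate
Conditions: P(OEt)3, neat, 90 °C
Reagents that add atoms: triethyl phosphite, CCOP(OCC)OCC
Why: Michaelis–Arbuzov reaction of the activated primary bromide, driven by loss of bromoethane.

Step 4
Reactants: 2 2,4-bis(allyloxy)benzaldehyde; 6 diethyl {2-[(R)-4-benzyl-2-oxooxazolidin-3-yl]-2-oxoethyl}phosphonate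
Product: 7 (R)-4-benzyl-3-{(E)-3-[2,4-bis(allyloxy)phenyl]acryloyl}oxazolidin-2-one
Conditions: LiCl, i-Pr2NEt, MeCN, rt
Reagents that add atoms: none
Why: Masamune–Roush Horner–Wadsworth–Emmons olefination of a stabilised phosphonate gives the E-enoyl imide under conditions too mild to open the imide.

Step 5
Reactants: 1 2,4-dihydroxybenzaldehyde
Product: 8 2,4-dihydroxy-5-iodobenzaldehyde
Conditions: ICl, AcOH, rt
Reagents that add atoms: iodine monochloride, ClI
Why: Electrophilic aromatic iodination at C-5, which is para to the 2-OH and ortho to the 4-OH and less hindered than C-3 between the two hydroxyl groups.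

Step 6
Reactants: 8 2,4-dihydroxy-5-iodobenzaldehyde
Product: 9 2,4-bis(allyloxy)-5-iodobenzaldehyde
Conditions: allyl bromide (2.5 equiv), K2CO3, DMF, 50 °C
Reagents that add atoms: allyl bromide, C=CCBr
Why: Williamson etherification of both phenols; the aryl iodide is inert to carbonate.

Step 7
Reactants: 9 2,4-bis(allyloxy)-5-iodobenzaldehyde; 10 diethyl (2-methylallyl)phosphonate
Product: 11 1,5-bis(allyloxy)-2-iodo-4-[(E)-3-methylbuta-1,3-dien-1-yl]benzene
Conditions: 10, n-BuLi, THF, −78 °C; then 9, −78 °C → rt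
Reagents that add atoms: none
Why: Horner–Wadsworth–Emmons olefination with the preformed lithiated allylic phosphonate (no free alkyllithium meets the aryl iodide) gives the E-1-aryl diene.

Step 8
Reactants: 8 2,4-dihydroxy-5-iodobenzaldehyde
Product: 12 4-(allyloxy)-2-hydroxy-5-iodobenzaldehyde
Conditions: allyl bromide (1.05 equiv), NaHCO3, MeCN, 60 °C
Reagents that add atoms: allyl bromide, C=CCBr
Why: Regioselective Williamson etherification, because the 4-OH is the more acidic phenol while the 2-OH is hydrogen-bonded to the formyl group and is not deprotonated by the weak base.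

Step 9
Reactants: 12 4-(allyloxy)-2-hydroxy-5-iodobenzaldehyde
Product: 13 4-(allyloxy)-5-iodo-2-(triisopropylsilyloxy)benzaldehyde
Conditions: i-Pr3SiOTf, 2,6-lutidine, CH2Cl2, 0 °C
Reagents that add atoms: triisopropylsilyl trifluoromethanesulfonate, CC(C)[Si](OS(=O)(=O)C(F)(F)F)(C(C)C)C(C)C
Why: Silylation of the chelated phenol with the reactive silyl triflate marks O-2 of this ring with a fluoride-labile group that is orthogonal to the allyl ethers.

Step 10
Reactants: 13 4-(allyloxy)-5-iodo-2-(triisopropylsilyloxy)benzaldehyde; 10 diethyl (2-methylallyl)phosphonate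
Product: 14 {5-(allyloxy)-4-iodo-2-[(E)-3-methylbuta-1,3-dien-1-yl]phenoxy}triisopropylsilane
Conditions: 10, n-BuLi, THF, −78 °C; then 13, −78 °C → rt
Reagents that add atoms: none
Why: Horner–Wadsworth–Emmons olefination as in step 7; the bulky triisopropylsilyl ether resists migration to the intermediate alkoxide.

Step 11
Reactants: 7 (R)-4-benzyl-3-{(E)-3-[2,4-bis(allyloxy)phenyl]acryloyl}oxazolidin-2-one; 11 1,5-bis(allyloxy)-2-iodo-4-[(E)-3-methylbuta-1,3-dien-1-yl]benzene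
Product: 15 (R)-4-benzyl-3-{(1S,2R,6R)-2-[2,4-bis(allyloxy)-5-iodophenyl]-6-[2,4-bis(allyloxy)phenyl]-4-methylcyclohex-3-ene-1-carbonyl}oxazolidin-2-one
Conditions: Me2AlCl (1.5 equiv), CH2Cl2, −40 → −15 °C
Reagents that add atoms: none
Why: Evans auxiliary-controlled Diels–Alder reaction in which Me2AlCl chelates both imide carbonyls (s-cis enoyl) and the diene adds endo to the face away from the benzyl group with the aryl-bearing terminus bonding to the α-carbon; endo addition gives 3,4-cis, the E-alkene gives 4,5-trans, and the auxiliary fixes the absolute sense as (3R,4S,5R).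

Step 12
Reactants: 15 (R)-4-benzyl-3-{(1S,2R,6R)-2-[2,4-bis(allyloxy)-5-iodophenyl]-6-[2,4-bis(allyloxy)phenyl]-4-methylcyclohex-3-ene-1-carbonyl}oxazolidin-2-one
Product: 16 {(1S,2R,6R)-2-[2,4-bis(allyloxy)-5-iodophenyl]-6-[2,4-bis(allyloxy)phenyl]-4-methylcyclohex-3-en-1-yl}methanol
Conditions: LiBH4, H2O (1 equiv), Et2O, 0 °C
Reagents that add atoms: none
Why: Reductive cleavage of the N-acyl oxazolidinone at the exocyclic carbonyl gives the primary alcohol without touching the aryl iodide, the allyl ethers or the three stereocentres.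

Step 13
Reactants: 7 (R)-4-benzyl-3-{(E)-3-[2,4-bis(allyloxy)phenyl]acryloyl}oxazolidin-2-one; 14 {5-(allyloxy)-4-iodo-2-[(E)-3-methylbuta-1,3-dien-1-yl]phenoxy}triisopropylsilane
Product: 17 (R)-4-benzyl-3-{(1S,2R,6R)-2-[4-(allyloxy)-5-iodo-2-(triisopropylsilyloxy)phenyl]-6-[2,4-bis(allyloxy)phenyl]-4-methylcyclohex-3-ene-1-carbonyl}oxazolidin-2-one
Conditions: Me2AlCl (1.5 equiv), CH2Cl2, −40 → −15 °C
Reagents that add atoms: none
Why: The same chelate-controlled endo Diels–Alder reaction as in step 11 sets the three stereocentres as (3R,4S,5R) with the acyl group cis to the silyloxy-bearing aryl ring.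

Step 14
Reactants: 17 (R)-4-benzyl-3-{(1S,2R,6R)-2-[4-(allyloxy)-5-iodo-2-(triisopropylsilyloxy)phenyl]-6-[2,4-bis(allyloxy)phenyl]-4-methylcyclohex-3-ene-1-carbonyl}oxazolidin-2-one
Product: 19 (6aS,7R,10aR)-3-(allyloxy)-7-[2,4-bis(allyloxy)phenyl]-2-iodo-9-methyl-6a,7,8,10a-tetrahydro-6H-benzo[c]chromen-6-one (cis-fused lactone), via tetrabutylammonium phenoxide 18 (not isolated)
Conditions: Bu4NF (1.1 equiv), THF, 0 °C → rt; AcOH quench
Reagents that add atoms: none
Why: Fluoride desilylation frees the phenoxide ortho to C-3, which attacks the cis-disposed imide carbonyl in a six-membered lactonization that expels the auxiliary and retains the cis C-3/C-4 relationship.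

Step 15
Reactants: 19 (6aS,7R,10aR)-3-(allyloxy)-7-[2,4-bis(allyloxy)phenyl]-2-iodo-9-methyl-6a,7,8,10a-tetrahydro-6H-benzo[c]chromen-6-one (cis-fused lactone)
Product: 20 (6aR,7R,10aR)-3-(allyloxy)-7-[2,4-bis(allyloxy)phenyl]-2-iodo-9-methyl-6a,7,8,10a-tetrahydro-6H-benzo[c]chromen-6-one (trans-fused lactone)
Conditions: DBU (0.3 equiv), toluene, 40 °C
Reagents that add atoms: none
Why: Base-mediated epimerization through the lactone enolate under thermodynamic control favours the trans-fused benzo[c]chromenone (the 7-aryl group can sit axial in either isomer, so ring fusion decides), inverting C-4 to give the (3R,4R,5R) array of ring B.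

Step 16
Reactants: 20 (6aR,7R,10aR)-3-(allyloxy)-7-[2,4-bis(allyloxy)phenyl]-2-iodo-9-methyl-6a,7,8,10a-tetrahydro-6H-benzo[c]chromen-6-one (trans-fused lactone)
Product: 21 (1R,2R,6R)-2-[4-(allyloxy)-2-hydroxy-5-iodophenyl]-6-[2,4-bis(allyloxy)phenyl]-N-methoxy-N,4-dimethylcyclohex-3-ene-1-carboxamide
Conditions: MeNH(OMe)·HCl, AlMe3, CH2Cl2, 0 °C → rt
Reagents that add atoms: N,O-dimethylhydroxylamine hydrochloride, CNOC.Cl
Why: Weinreb aminolysis of the aryl lactone by the aluminium amide is non-basic, so the newly set C-4 centre is kept while the phenol is released.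

Step 17
Reactants: 21 (1R,2R,6R)-2-[4-(allyloxy)-2-hydroxy-5-iodophenyl]-6-[2,4-bis(allyloxy)phenyl]-N-methoxy-N,4-dimethylcyclohex-3-ene-1-carboxamide
Product: 22 (1R,2R,6R)-2-[2,4-bis(allyloxy)-5-iodophenyl]-6-[2,4-bis(allyloxy)phenyl]-N-methoxy-N,4-dimethylcyclohex-3-ene-1-carboxamide
Conditions: allyl bromide, K2CO3, DMF, rt
Reagents that add atoms: allyl bromide, C=CCBr
Why: Williamson etherification of the free phenol; the Weinreb amide is inert to carbonate and its α-centre is not enolized.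

Step 18
Reactants: 16 {(1S,2R,6R)-2-[2,4-bis(allyloxy)-5-iodophenyl]-6-[2,4-bis(allyloxy)phenyl]-4-methylcyclohex-3-en-1-yl}methanol; 22 (1R,2R,6R)-2-[2,4-bis(allyloxy)-5-iodophenyl]-6-[2,4-bis(allyloxy)phenyl]-N-methoxy-N,4-dimethylcyclohex-3-ene-1-carboxamide
Product: 24 {(1S,2R,6R)-2-{2,4-bis(allyloxy)-5-[(1R,2R,6R)-2-(2,4-bis(allyloxy)-5-iodophenyl)-6-(2,4-bis(allyloxy)phenyl)-4-methylcyclohex-3-ene-1-carbonyl]phenyl}-6-[2,4-bis(allyloxy)phenyl]-4-methylcyclohex-3-en-1-yl}methanol, via aryl Grignard reagent 23 (not isolated)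
Conditions: 16, i-PrMgCl (1.0 equiv), THF, −20 °C; i-PrMgCl·LiCl (1.1 equiv), 0 °C → rt; then 22, rt → 40 °C; aq NH4Cl
Reagents that add atoms: none
Why: Iodine–magnesium exchange on the alkoxide of 16 followed by Weinreb ketone synthesis, in which the magnesium-chelated tetrahedral intermediate prevents over-addition and enolization at C-4 of ring B, and the aryl iodide of 22 does not exchange with an aryl Grignard reagent.

Step 19
Reactants: 24 the keto alcohol of step 18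
Product: 25 (1S,2R,6R)-2-{2,4-bis(allyloxy)-5-[(1R,2R,6R)-2-(2,4-bis(allyloxy)-5-iodophenyl)-6-(2,4-bis(allyloxy)phenyl)-4-methylcyclohex-3-ene-1-carbonyl]phenyl}-6-[2,4-bis(allyloxy)phenyl]-4-methylcyclohex-3-ene-1-carbaldehyde
Conditions: Dess–Martin periodinane, NaHCO3, CH2Cl2, 0 °C → rt
Reagents that add atoms: none
Why: Buffered Dess–Martin oxidation converts the primary alcohol into the aldehyde without epimerizing the adjacent C-4 of ring A.

Step 20
Reactants: 25 the keto aldehyde of step 19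
Product: 26 macrocyclic hydroxy ketone: the octa-O-allyl ether of the target in which the carbonyl attached to C-4 of ring A is CH(OH) (both carbinol epimers)
Conditions: CrCl2 (10 equiv), NiCl2 (0.1 equiv), DMF/THF, 0.002 M, rt, slow addition of 25
Reagents that add atoms: none
Why: Nozaki–Hiyama–Kishi macrocyclization, in which zerovalent nickel inserts into the aryl iodide and transmetalation gives an aryl species of trivalent chromium that adds to the aldehyde but not to the ketone under non-basic conditions, closing the 12-membered ring; the new carbinol centre forms as a mixture that the next step erases.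

Step 21
Reactants: 26 the macrocyclic hydroxy ketone of step 20
Product: 27 octa-O-allyl ether of the target (macrocyclic diketone)
Conditions: Dess–Martin periodinane, NaHCO3, CH2Cl2, rt
Reagents that add atoms: none
Why: Dess–Martin oxidation of the benzylic secondary alcohol gives the second aryl ketone and removes the carbinol stereocentre without affecting the two α-centres.

Step 22
Reactants: 27 octa-O-allyl ether of the target
Product: 28 the target, CNP0244682.3
Conditions: Pd(PPh3)4 (0.2 equiv), morpholine (40 equiv), THF, rt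
Reagents that add atoms: none
Why: Tsuji–Trost deallylation, in which zerovalent palladium ionizes each aryl allyl ether to a π-allyl complex that morpholine traps; these neutral conditions leave both ring alkenes and both epimerizable C-4 centres untouched and avoid acid-induced ketalization.

## Compound list

1 | 2,4-dihydroxybenzaldehyde | O=Cc1ccc(O)cc1O | starting material
2 | 2,4-bis(allyloxy)benzaldehyde | O=Cc1ccc(OCC=C)cc1OCC=C | intermediate
3 | (R)-4-benzyloxazolidin-2-one | O=C1N[C@H](Cc2ccccc2)CO1 | starting material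
4 | bromoacetyl bromide | BrCC(Br)=O | starting material
5 | (R)-4-benzyl-3-(bromoacetyl)oxazolidin-2-one | O=C(CBr)N1[C@H](Cc2ccccc2)COC1=O | intermediate
6 | diethyl {2-[(R)-4-benzyl-2-oxooxazolidin-3-yl]-2-oxoethyl}phosphonate | CCOP(=O)(CC(=O)N1[C@H](Cc2ccccc2)COC1=O)OCC | intermediate
7 | (R)-4-benzyl-3-{(E)-3-[2,4-bis(allyloxy)phenyl]acryloyl}oxazolidin-2-one | O=C(/C=C/c1ccc(OCC=C)cc1OCC=C)N1[C@H](Cc2ccccc2)COC1=O | intermediate
8 | 2,4-dihydroxy-5-iodobenzaldehyde | O=Cc1cc(I)c(O)cc1O | intermediate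
9 | 2,4-bis(allyloxy)-5-iodobenzaldehyde | O=Cc1cc(I)c(OCC=C)cc1OCC=C | intermediate
10 | diethyl (2-methylallyl)phosphonate | CCOP(=O)(CC(C)=C)OCC | starting material
11 | 1,5-bis(allyloxy)-2-iodo-4-[(E)-3-methylbuta-1,3-dien-1-yl]benzene | C=C(C)/C=C/c1cc(I)c(OCC=C)cc1OCC=C | intermediate
12 | 4-(allyloxy)-2-hydroxy-5-iodobenzaldehyde | O=Cc1cc(I)c(OCC=C)cc1O | intermediate
13 | 4-(allyloxy)-5-iodo-2-(triisopropylsilyloxy)benzaldehyde | O=Cc1cc(I)c(OCC=C)cc1O[Si](C(C)C)(C(C)C)C(C)C | intermediate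
14 | {5-(allyloxy)-4-iodo-2-[(E)-3-methylbuta-1,3-dien-1-yl]phenoxy}triisopropylsilane | C=C(C)/C=C/c1cc(I)c(OCC=C)cc1O[Si](C(C)C)(C(C)C)C(C)C | intermediate
15 | (R)-4-benzyl-3-{(1S,2R,6R)-2-[2,4-bis(allyloxy)-5-iodophenyl]-6-[2,4-bis(allyloxy)phenyl]-4-methylcyclohex-3-ene-1-carbonyl}oxazolidin-2-one | CC1=C[C@@H](c2cc(I)c(OCC=C)cc2OCC=C)[C@@H](C(=O)N2[C@H](Cc3ccccc3)COC2=O)[C@H](c2ccc(OCC=C)cc2OCC=C)C1 | intermediate
16 | {(1S,2R,6R)-2-[2,4-bis(allyloxy)-5-iodophenyl]-6-[2,4-bis(allyloxy)phenyl]-4-methylcyclohex-3-en-1-yl}methanol (fragment A) | CC1=C[C@@H](c2cc(I)c(OCC=C)cc2OCC=C)[C@@H](CO)[C@H](c2ccc(OCC=C)cc2OCC=C)C1 | intermediate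
17 | (R)-4-benzyl-3-{(1S,2R,6R)-2-[4-(allyloxy)-5-iodo-2-(triisopropylsilyloxy)phenyl]-6-[2,4-bis(allyloxy)phenyl]-4-methylcyclohex-3-ene-1-carbonyl}oxazolidin-2-one | CC1=C[C@@H](c2cc(I)c(OCC=C)cc2O[Si](C(C)C)(C(C)C)C(C)C)[C@@H](C(=O)N2[C@H](Cc3ccccc3)COC2=O)[C@H](c2ccc(OCC=C)cc2OCC=C)C1 | intermediate
18 | tetrabutylammonium phenoxide of desilylated 17 (O⁻ ortho to the cyclohexenyl group on the iodoaryl ring) | CC1=C[C@@H](c2cc(I)c(OCC=C)cc2[O-])[C@@H](C(=O)N2[C@H](Cc3ccccc3)COC2=O)[C@H](c2ccc(OCC=C)cc2OCC=C)C1.CCCC[N+](CCCC)(CCCC)CCCC | intermediate (not isolated)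
19 | (6aS,7R,10aR)-3-(allyloxy)-7-[2,4-bis(allyloxy)phenyl]-2-iodo-9-methyl-6a,7,8,10a-tetrahydro-6H-benzo[c]chromen-6-one (cis-fused lactone) | CC1=C[C@H]2c3cc(I)c(OCC=C)cc3OC(=O)[C@H]2[C@H](c2ccc(OCC=C)cc2OCC=C)C1 | intermediate
20 | (6aR,7R,10aR)-3-(allyloxy)-7-[2,4-bis(allyloxy)phenyl]-2-iodo-9-methyl-6a,7,8,10a-tetrahydro-6H-benzo[c]chromen-6-one (trans-fused lactone) | CC1=C[C@H]2c3cc(I)c(OCC=C)cc3OC(=O)[C@@H]2[C@H](c2ccc(OCC=C)cc2OCC=C)C1 | intermediate
21 | (1R,2R,6R)-2-[4-(allyloxy)-2-hydroxy-5-iodophenyl]-6-[2,4-bis(allyloxy)phenyl]-N-methoxy-N,4-dimethylcyclohex-3-ene-1-carboxamide | CC1=C[C@@H](c2cc(I)c(OCC=C)cc2O)[C@H](C(=O)N(C)OC)[C@H](c2ccc(OCC=C)cc2OCC=C)C1 | intermediate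
22 | (1R,2R,6R)-2-[2,4-bis(allyloxy)-5-iodophenyl]-6-[2,4-bis(allyloxy)phenyl]-N-methoxy-N,4-dimethylcyclohex-3-ene-1-carboxamide (fragment B) | CC1=C[C@@H](c2cc(I)c(OCC=C)cc2OCC=C)[C@H](C(=O)N(C)OC)[C@H](c2ccc(OCC=C)cc2OCC=C)C1 | intermediate
23 | aryl Grignard reagent from 16 (ArMgCl in place of ArI, CH2OMgCl in place of CH2OH) | CC1=C[C@@H](c2cc([Mg]Cl)c(OCC=C)cc2OCC=C)[C@@H](CO[Mg]Cl)[C@H](c2ccc(OCC=C)cc2OCC=C)C1 | intermediate (not isolated)
24 | {(1S,2R,6R)-2-{2,4-bis(allyloxy)-5-[(1R,2R,6R)-2-(2,4-bis(allyloxy)-5-iodophenyl)-6-(2,4-bis(allyloxy)phenyl)-4-methylcyclohex-3-ene-1-carbonyl]phenyl}-6-[2,4-bis(allyloxy)phenyl]-4-methylcyclohex-3-en-1-yl}methanol | CC1=C[C@@H](c2cc(C(=O)[C@H]3[C@@H](C=C(C)C[C@H]3c3ccc(OCC=C)cc3OCC=C)c3cc(I)c(OCC=C)cc3OCC=C)c(OCC=C)cc2OCC=C)[C@@H](CO)[C@H](c2ccc(OCC=C)cc2OCC=C)C1 | intermediate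
25 | (1S,2R,6R)-2-{2,4-bis(allyloxy)-5-[(1R,2R,6R)-2-(2,4-bis(allyloxy)-5-iodophenyl)-6-(2,4-bis(allyloxy)phenyl)-4-methylcyclohex-3-ene-1-carbonyl]phenyl}-6-[2,4-bis(allyloxy)phenyl]-4-methylcyclohex-3-ene-1-carbaldehyde | CC1=C[C@@H](c2cc(C(=O)[C@H]3[C@@H](C=C(C)C[C@H]3c3ccc(OCC=C)cc3OCC=C)c3cc(I)c(OCC=C)cc3OCC=C)c(OCC=C)cc2OCC=C)[C@@H](C=O)[C@H](c2ccc(OCC=C)cc2OCC=C)C1 | intermediate
26 | macrocyclic hydroxy ketone: octa-O-allyl ether of the target with CH(OH) in place of the carbonyl on C-4 of ring A (both carbinol epimers) | CC1=C[C@H]2c3cc(c(OCC=C)cc3OCC=C)C(=O)[C@H]3[C@@H](C=C(C)C[C@H]3c3ccc(OCC=C)cc3OCC=C)c3cc(c(OCC=C)cc3OCC=C)C(O)[C@H]2[C@H](c2ccc(OCC=C)cc2OCC=C)C1 | intermediate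
27 | octa-O-allyl ether of the target (macrocyclic diketone) | CC1=C[C@H]2c3cc(c(OCC=C)cc3OCC=C)C(=O)[C@H]3[C@@H](C=C(C)C[C@H]3c3ccc(OCC=C)cc3OCC=C)c3cc(c(OCC=C)cc3OCC=C)C(=O)[C@H]2[C@H](c2ccc(OCC=C)cc2OCC=C)C1 | intermediate
28 | CNP0244682.3: 12-membered diketone macrocycle in which each 4,6-disubstituted resorcinol ring joins C-3 of one 1-methyl-5-(2,4-dihydroxyphenyl)cyclohexene to the C-4 carbonyl of the other; ring A (3R,4S,5R), ring B (3R,4R,5R) | CC1=C[C@H]2c3cc(c(O)cc3O)C(=O)[C@H]3[C@@H](C=C(C)C[C@H]3c3ccc(O)cc3O)c3cc(c(O)cc3O)C(=O)[C@H]2[C@H](c2ccc(O)cc2O)C1 | target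

## Step count

Total step count: 22.
Longest linear sequence: 14 steps (1 → 8 → 12 → 13 → 14 → 17 → 19 → 20 → 21 → 22 → 24 → 25 → 26 → 27 → 28; steps 5, 8, 9, 10 and 13 to 22).

## Steps most likely to fail

Step 15 (lactone epimerization). The preference for the trans-fused lactone is a thermodynamic argument, not a measured value, and the equilibrium could stall at a mixture.

Step 18 (fragment union). A hindered ortho-alkoxy aryl Grignard reagent must attack an α,β-branched Weinreb amide, and the iodine–magnesium exchange on an electron-rich arene is slow. The fallback makes the ketone at the alcohol oxidation level by carbonyl addition of an organocerium reagent; it sets out from 22 and 16 and comes back at 25. i-Bu2AlH (THF, −78 °C) reduces 22 to (1R,2R,6R)-2-[2,4-bis(allyloxy)-5-iodophenyl]-6-[2,4-bis(allyloxy)phenyl]-4-methylcyclohex-3-ene-1-carbaldehyde F1. Compound 16 is treated with n-BuLi (2.1 equiv, −78 °C; alkoxide formation, then iodine–lithium exchange) and anhydrous CeCl3, and the aryl cerium reagent adds to F1 to give the diol analogue of 24 with CH(OH) in place of the ketone F2 (both carbinol epimers). Dess–Martin oxidation of both hydroxyl groups of F2 gives 25.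

Step 20 (macrocyclization). The ring is a strained [3.3]metacyclophane, the aldehyde on ring A is flanked by a cis aryl group, and low-valent nickel may attack the allyl ethers. The fallback exchanges the order of the two ketone-forming events so that the ring is closed at the less hindered aldehyde on ring B; it sets out from 15 and 20 and comes back at 27. AlMe3/MeNH(OMe)·HCl converts 15 into (1S,2R,6R)-2-[2,4-bis(allyloxy)-5-iodophenyl]-6-[2,4-bis(allyloxy)phenyl]-N-methoxy-N,4-dimethylcyclohex-3-ene-1-carboxamide F3. LiBH4 reduces lactone 20 to 5-(allyloxy)-2-{(1R,5R,6R)-5-[2,4-bis(allyloxy)phenyl]-6-(hydroxymethyl)-3-methylcyclohex-2-en-1-yl}-4-iodophenol F4, and allyl bromide/K2CO3 gives {(1R,2R,6R)-2-[2,4-bis(allyloxy)-5-iodophenyl]-6-[2,4-bis(allyloxy)phenyl]-4-methylcyclohex-3-en-1-yl}methanol F5. Iodine–magnesium exchange on F5 (i-PrMgCl, then i-PrMgCl·LiCl) and addition to F3 gives the keto alcohol {(1R,2R,6R)-2-{2,4-bis(allyloxy)-5-[(1S,2R,6R)-2-(2,4-bis(allyloxy)-5-iodophenyl)-6-(2,4-bis(allyloxy)phenyl)-4-methylcyclohex-3-ene-1-carbonyl]phenyl}-6-[2,4-bis(allyloxy)phenyl]-4-methylcyclohex-3-en-1-yl}methanol F6. Dess–Martin oxidation gives the corresponding keto aldehyde (1R,2R,6R)-2-{2,4-bis(allyloxy)-5-[(1S,2R,6R)-2-(2,4-bis(allyloxy)-5-iodophenyl)-6-(2,4-bis(allyloxy)phenyl)-4-methylcyclohex-3-ene-1-carbonyl]phenyl}-6-[2,4-bis(allyloxy)phenyl]-4-methylcyclohex-3-ene-1-carbaldehyde F7. CrCl2/NiCl2 at high dilution then closes the ring between the iodoarene on ring A and the ring B aldehyde to give the macrocyclic hydroxy ketone isomeric with 26, carrying CH(OH) on C-4 of ring B F8, and Dess–Martin oxidation gives 27.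

## Further compounds

F1 | step 18 | (1R,2R,6R)-2-[2,4-bis(allyloxy)-5-iodophenyl]-6-[2,4-bis(allyloxy)phenyl]-4-methylcyclohex-3-ene-1-carbaldehyde | CC1=C[C@@H](c2cc(I)c(OCC=C)cc2OCC=C)[C@H](C=O)[C@H](c2ccc(OCC=C)cc2OCC=C)C1
F2 | step 18 | diol analogue of 24 with CH(OH) in place of the ketone (both carbinol epimers) | CC1=C[C@@H](c2cc(C(O)[C@H]3[C@@H](C=C(C)C[C@H]3c3ccc(OCC=C)cc3OCC=C)c3cc(I)c(OCC=C)cc3OCC=C)c(OCC=C)cc2OCC=C)[C@@H](CO)[C@H](c2ccc(OCC=C)cc2OCC=C)C1
F3 | step 20 | (1S,2R,6R)-2-[2,4-bis(allyloxy)-5-iodophenyl]-6-[2,4-bis(allyloxy)phenyl]-N-methoxy-N,4-dimethylcyclohex-3-ene-1-carboxamide | CC1=C[C@@H](c2cc(I)c(OCC=C)cc2OCC=C)[C@@H](C(=O)N(C)OC)[C@H](c2ccc(OCC=C)cc2OCC=C)C1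
F4 | step 20 | 5-(allyloxy)-2-{(1R,5R,6R)-5-[2,4-bis(allyloxy)phenyl]-6-(hydroxymethyl)-3-methylcyclohex-2-en-1-yl}-4-iodophenol | CC1=C[C@@H](c2cc(I)c(OCC=C)cc2O)[C@H](CO)[C@H](c2ccc(OCC=C)cc2OCC=C)C1
F5 | step 20 | {(1R,2R,6R)-2-[2,4-bis(allyloxy)-5-iodophenyl]-6-[2,4-bis(allyloxy)phenyl]-4-methylcyclohex-3-en-1-yl}methanol | CC1=C[C@@H](c2cc(I)c(OCC=C)cc2OCC=C)[C@H](CO)[C@H](c2ccc(OCC=C)cc2OCC=C)C1
F6 | step 20 | {(1R,2R,6R)-2-{2,4-bis(allyloxy)-5-[(1S,2R,6R)-2-(2,4-bis(allyloxy)-5-iodophenyl)-6-(2,4-bis(allyloxy)phenyl)-4-methylcyclohex-3-ene-1-carbonyl]phenyl}-6-[2,4-bis(allyloxy)phenyl]-4-methylcyclohex-3-en-1-yl}methanol | CC1=C[C@@H](c2cc(C(=O)[C@@H]3[C@@H](C=C(C)C[C@H]3c3ccc(OCC=C)cc3OCC=C)c3cc(I)c(OCC=C)cc3OCC=C)c(OCC=C)cc2OCC=C)[C@H](CO)[C@H](c2ccc(OCC=C)cc2OCC=C)C1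
F7 | step 20 | (1R,2R,6R)-2-{2,4-bis(allyloxy)-5-[(1S,2R,6R)-2-(2,4-bis(allyloxy)-5-iodophenyl)-6-(2,4-bis(allyloxy)phenyl)-4-methylcyclohex-3-ene-1-carbonyl]phenyl}-6-[2,4-bis(allyloxy)phenyl]-4-methylcyclohex-3-ene-1-carbaldehyde | CC1=C[C@@H](c2cc(C(=O)[C@@H]3[C@@H](C=C(C)C[C@H]3c3ccc(OCC=C)cc3OCC=C)c3cc(I)c(OCC=C)cc3OCC=C)c(OCC=C)cc2OCC=C)[C@H](C=O)[C@H](c2ccc(OCC=C)cc2OCC=C)C1
F8 | step 20 | macrocyclic hydroxy ketone isomeric with 26: octa-O-allyl ether of the target with CH(OH) in place of the carbonyl on C-4 of ring B (both carbinol epimers) | CC1=C[C@H]2c3cc(c(OCC=C)cc3OCC=C)C(O)[C@H]3[C@@H](C=C(C)C[C@H]3c3ccc(OCC=C)cc3OCC=C)c3cc(c(OCC=C)cc3OCC=C)C(=O)[C@H]2[C@H](c2ccc(OCC=C)cc2OCC=C)C1
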